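**Plan**

1. Retrosynthesis: the O–Si bonds at O7 and O2' and the O–CH3 bond at O5 are cut first. Then follow the C2–C3 bond of ring C (back to an ortho-OCH3 on ring A and a diazo carbon), the C=N2 bond, the C3–C1' bond to ring B, the C4–C4a bond and the C3'–geranyl bond.
2. Enabling feature: C2 of ring C is a CH2 held between O1 and the stereogenic C3, so it can start as the methyl carbon of a methoxy group ortho to the ketone on ring A. In a 2,6-dimethoxyaryl ketone both such groups are equivalent, and the unused one ends as 5-OH.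
3. Forward: ring B is built up by two directed lithiations of 3-methoxyphenol MOM ether (geranyl chain first, then Br), ring A by lithiation and acetylation of silylated 3,5-dimethoxyphenol. Palladium joins them to a deoxybenzoin, diazo transfer follows, and ring C, the only ring made, closes in the rhodium step.
4. Stereochemistry: C3 (S), the single stereocentre, is created in the ring-closing C–H insertion under control of the chiral dirhodium carboxylate. The E-alkene comes with geranyl bromide, and the two later steps avoid base so that C3 is not enolised.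

Key step: step 10

Abbreviations: geranyl = (2E)-3,7-dimethylocta-2,6-dien-1-yl; MOM = methoxymethyl; TBS = tert-butyldimethylsilyl; TIPS = triisopropylsilyl; p-ABSA = 4-acetamidobenzenesulfonyl azide.

Assumption: the facial sense of Rh2(PTAD)4 on this substrate cannot be predicted with certainty; whichever catalyst enantiomer favours (3S) in a pilot run would be used in step 10.

**Route**

Step 1
Reactants: 1 3-methoxyphenol
Product: 2 1-methoxy-3-(methoxymethoxy)benzene
Conditions: MOMCl, iPr2NEt, CH2Cl2, 0 °C → rt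
Reagents that add atoms: chloromethyl methyl ether (MOMCl), SMILES COCCl
Why: Williamson-type O-alkylation of the phenol with the reactive α-chloro ether under amine base gives the MOM ether that will direct both ring lithiations.

Step 2
Reactants: 2 1-methoxy-3-(methoxymethoxy)benzene; 3 geranyl bromide
Product: 5 2-geranyl-1-methoxy-3-(methoxymethoxy)benzene, via aryllithium 4 (not isolated)
Conditions: n-BuLi, THF, 0 °C → rt; CuBr·SMe2 (10 mol %), then 3, −78 °C → rt
Reagents that add atoms: none
Why: Directed ortho-metalation occurs at the carbon flanked by the OMOM and OMe groups, where both oxygens hold the lithium, and copper-catalysed SN2 allylation of aryllithium 4 by the primary allylic bromide attaches the chain with its E-alkene untouched.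

Step 3
Reactants: 5 2-geranyl-1-methoxy-3-(methoxymethoxy)benzene
Product: 7 1-bromo-3-geranyl-4-methoxy-2-(methoxymethoxy)benzene, via aryllithium 6 (not isolated)
Conditions: n-BuLi, TMEDA, Et2O, 0 °C; then BrCCl2CCl2Br, −78 °C → rt
Reagents that add atoms: 1,2-dibromo-1,1,2,2-tetrachloroethane, SMILES BrC(Cl)(Cl)C(Cl)(Cl)Br
Why: A second directed ortho-metalation is steered by the MOM ether, the stronger of the two directing groups, to the free carbon next to it (ring deprotonation being kinetically preferred over lateral deprotonation of the ArCH2 group with n-BuLi/TMEDA), and aryllithium 6 takes bromine from the electrophilic bromine donor.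

Step 4
Reactants: 7 1-bromo-3-geranyl-4-methoxy-2-(methoxymethoxy)benzene
Product: 8 6-bromo-2-geranyl-3-methoxyphenol
Conditions: conc. HCl (cat.), MeOH, 40 °C
Reagents that add atoms: none
Why: Acid-catalysed acetal methanolysis removes the MOM group, whose OCH2O hydrogens would otherwise be the preferred site of carbene insertion in step 10, under conditions too mild to protonate the trisubstituted alkenes.

Step 5
Reactants: 8 6-bromo-2-geranyl-3-methoxyphenol
Product: 9 (6-bromo-2-geranyl-3-methoxyphenoxy)(tert-butyl)dimethylsilane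
Conditions: TBSCl, imidazole, DMF, rt → 40 °C
Reagents that add atoms: tert-butyldimethylsilyl chloride (TBSCl), SMILES CC(C)(C)[Si](C)(C)Cl
Why: Imidazole-promoted silyl ether formation puts on the phenol a protecting group that has no C–H bond next to oxygen and can later be removed by fluoride without base.

Step 6
Reactants: 10 3,5-dimethoxyphenol
Product: 11 (3,5-dimethoxyphenoxy)tri(propan-2-yl)silane
Conditions: TIPSCl, imidazole, DMF, rt
Reagents that add atoms: triisopropylsilyl chloride (TIPSCl), SMILES CC(C)[Si](Cl)(C(C)C)C(C)C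
Why: Silyl ether formation gives a bulky, poorly coordinating OTIPS group that withstands n-BuLi and the later basic steps and leaves the carbon between the two methoxy groups as the only well-activated site for lithiation.

Step 7
Reactants: 11 (3,5-dimethoxyphenoxy)tri(propan-2-yl)silane; 12 N-methoxy-N-methylacetamide
Product: 15 1-[2,6-dimethoxy-4-(triisopropylsilyloxy)phenyl]ethanone, via aryllithium 13 (not isolated), via lithium alkoxide adduct 14 (not isolated)
Conditions: n-BuLi, THF, 0 °C → rt; then 12, −78 → 0 °C; H2O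
Reagents that add atoms: none
Why: Directed ortho-metalation between the two methoxy groups gives aryllithium 13, and its addition to the N-methoxy-N-methylamide stops at the chelated tetrahedral alkoxide 14 (Weinreb ketone synthesis), which releases the methyl ketone on aqueous quench.

Step 8
Reactants: 15 1-[2,6-dimethoxy-4-(triisopropylsilyloxy)phenyl]ethanone; 9 (6-bromo-2-geranyl-3-methoxyphenoxy)(tert-butyl)dimethylsilane
Product: 16 2-[2-(tert-butyldimethylsilyloxy)-3-geranyl-4-methoxyphenyl]-1-[2,6-dimethoxy-4-(triisopropylsilyloxy)phenyl]ethanone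
Conditions: Pd(OAc)2 (2 mol %), XPhos (4 mol %), K3PO4, toluene, 80 °C
Reagents that add atoms: none
Why: Palladium-catalysed α-arylation of a ketone enolate (Buchwald–Hartwig type) joins the methyl carbon of 15 to the brominated carbon of 9 and so forms the C3–C1' bond, the mild phosphate base sparing the aryl silyl ethers while the ortho substituent of the bromide and the greater acidity of the product hold the reaction at monoarylation.

Step 9
Reactants: 16 2-[2-(tert-butyldimethylsilyloxy)-3-geranyl-4-methoxyphenyl]-1-[2,6-dimethoxy-4-(triisopropylsilyloxy)phenyl]ethanone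
Product: 17 2-diazo-2-[2-(tert-butyldimethylsilyloxy)-3-geranyl-4-methoxyphenyl]-1-[2,6-dimethoxy-4-(triisopropylsilyloxy)phenyl]ethanone
Conditions: p-ABSA, DBU, MeCN (dry), 0 °C → rt
Reagents that add atoms: 4-acetamidobenzenesulfonyl azide (p-ABSA), SMILES CC(=O)Nc1ccc(S(=O)(=O)N=[N+]=[N-])cc1
Why: Regitz diazo transfer, in which the DBU-generated enolate of the benzylic ketone attacks the terminal nitrogen of the sulfonyl azide and the resulting triazene collapses to the α-aryl-α-diazo ketone and the sulfonamide.

Step 10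
Reactants: 17 2-diazo-2-[2-(tert-butyldimethylsilyloxy)-3-geranyl-4-methoxyphenyl]-1-[2,6-dimethoxy-4-(triisopropylsilyloxy)phenyl]ethanone
Product: 19 (3S)-3-[2-(tert-butyldimethylsilyloxy)-3-geranyl-4-methoxyphenyl]-5-methoxy-7-(triisopropylsilyloxy)chroman-4-one, via rhodium carbene 18 (not isolated)
Conditions: Rh2(PTAD)4 (1 mol %, the enantiomer that gives 3S), 4 Å MS, PhCF3, 0 °C → rt, slow addition of 17
Reagents that add atoms: none
Why: Proposed new method: the dirhodium tetracarboxylate expels N2 from 17 to give carbene 18, whose carbon bears ring B as donor and the aroyl group as acceptor, and a C–H bond of an ortho-methoxy group on ring A, made hydridic by the adjacent oxygen, adds across that carbon in a single concerted three-centre event that creates both C2–C3 and C3–H. The closest known reactions are the rhodium-carbene C–H insertions of 2-alkoxyaryl diazo ketones that give chroman-4-ones and the insertions of aryl-substituted donor–acceptor carbenes into methyl ether C–H bonds; their combination on an α-aryl-α-diazo ketone with enantiocontrol is the untested part. Ring C closes by 1,6 C–H insertion through a six-membered array (C3, C4, C4a, C8a, O1, C2). The stereocentre C3 is set by the chiral phthalimido-carboxylate pocket of Rh2(PTAD)4, which exposes one face of the carbene, and it should persist because its hydrogen arrives from carbon in a neutral, aprotic medium. The step needs insertion to win over oxonium ylide formation at the methoxy oxygen, over alkene attack and over other C–H bonds: a methyl group migrates poorly so ylide formation should be reversible and unproductive, the silyl ethers have no C–H next to oxygen, the geranyl chain sits meta to the carbene-bearing carbon and cannot reach it, and the two ortho-methoxy groups are equivalent so that either rotamer of the aroyl group is productive.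

Step 11
Reactants: 19 (3S)-3-[2-(tert-butyldimethylsilyloxy)-3-geranyl-4-methoxyphenyl]-5-methoxy-7-(triisopropylsilyloxy)chroman-4-one
Product: 21 (3S)-3-[2-(tert-butyldimethylsilyloxy)-3-geranyl-4-methoxyphenyl]-5-hydroxy-7-(triisopropylsilyloxy)chroman-4-one, via iodomagnesium phenoxide 20 (not isolated)
Conditions: MgI2·OEt2 (3 equiv), toluene/Et2O, 40 °C; pH 7 buffer
Reagents that add atoms: none
Why: Chelation-controlled ether cleavage, in which magnesium binds between the C4 carbonyl and the peri 5-methoxy oxygen so that iodide dealkylates only this methyl ether by SN2 attack, leaving the unchelated 4'-methoxy group, both silyl ethers and, in the absence of base, the C3 centre unchanged.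

Step 12
Reactants: 21 (3S)-3-[2-(tert-butyldimethylsilyloxy)-3-geranyl-4-methoxyphenyl]-5-hydroxy-7-(triisopropylsilyloxy)chroman-4-one
Product: 22 (3S)-3-(3-geranyl-2-hydroxy-4-methoxyphenyl)-5,7-dihydroxychroman-4-one (CNP0303304.1)
Conditions: HF·pyridine, pyridine, THF, 0 °C → rt
Reagents that add atoms: none
Why: Fluoride-mediated desilylation driven by Si–F bond formation frees the 7- and 2'-phenols in a weakly acidic, buffered medium in which the α-aryl ketone should not enolise, so the (3S) configuration is retained.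

**Compound list**

1 | 3-methoxyphenol | COc1cccc(O)c1 | starting material
2 | 1-methoxy-3-(methoxymethoxy)benzene | COCOc1cccc(OC)c1 | intermediate
3 | geranyl bromide, (2E)-1-bromo-3,7-dimethylocta-2,6-diene | BrC/C=C(\C)CCC=C(C)C | starting material
4 | [2-methoxy-6-(methoxymethoxy)phenyl]lithium | COCOc1cccc(OC)c1[Li] | intermediate
5 | 2-geranyl-1-methoxy-3-(methoxymethoxy)benzene | COCOc1cccc(OC)c1C/C=C(\C)CCC=C(C)C | intermediate
6 | [3-geranyl-4-methoxy-2-(methoxymethoxy)phenyl]lithium | COCOc1c([Li])ccc(OC)c1C/C=C(\C)CCC=C(C)C | intermediate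
7 | 1-bromo-3-geranyl-4-methoxy-2-(methoxymethoxy)benzene | COCOc1c(Br)ccc(OC)c1C/C=C(\C)CCC=C(C)C | intermediate
8 | 6-bromo-2-geranyl-3-methoxyphenol | Oc1c(Br)ccc(OC)c1C/C=C(\C)CCC=C(C)C | intermediate
9 | (6-bromo-2-geranyl-3-methoxyphenoxy)(tert-butyl)dimethylsilane | CC(C)(C)[Si](C)(C)Oc1c(Br)ccc(OC)c1C/C=C(\C)CCC=C(C)C | intermediate
10 | 3,5-dimethoxyphenol | COc1cc(O)cc(OC)c1 | starting material
11 | (3,5-dimethoxyphenoxy)tri(propan-2-yl)silane | COc1cc(OC)cc(O[Si](C(C)C)(C(C)C)C(C)C)c1 | intermediate
12 | N-methoxy-N-methylacetamide | CC(=O)N(C)OC | starting material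
13 | [2,6-dimethoxy-4-(triisopropylsilyloxy)phenyl]lithium | COc1cc(O[Si](C(C)C)(C(C)C)C(C)C)cc(OC)c1[Li] | intermediate
14 | lithium 1-[2,6-dimethoxy-4-(triisopropylsilyloxy)phenyl]-1-[methoxy(methyl)amino]ethanolate | COc1cc(O[Si](C(C)C)(C(C)C)C(C)C)cc(OC)c1C(C)(O[Li])N(C)OC | intermediate
15 | 1-[2,6-dimethoxy-4-(triisopropylsilyloxy)phenyl]ethanone | COc1cc(O[Si](C(C)C)(C(C)C)C(C)C)cc(OC)c1C(C)=O | intermediate
16 | 2-[2-(tert-butyldimethylsilyloxy)-3-geranyl-4-methoxyphenyl]-1-[2,6-dimethoxy-4-(triisopropylsilyloxy)phenyl]ethanone | COc1cc(O[Si](C(C)C)(C(C)C)C(C)C)cc(OC)c1C(=O)Cc1ccc(OC)c(C/C=C(\C)CCC=C(C)C)c1O[Si](C)(C)C(C)(C)C | intermediate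
17 | 2-diazo-2-[2-(tert-butyldimethylsilyloxy)-3-geranyl-4-methoxyphenyl]-1-[2,6-dimethoxy-4-(triisopropylsilyloxy)phenyl]ethanone | COc1cc(O[Si](C(C)C)(C(C)C)C(C)C)cc(OC)c1C(=O)C(=[N+]=[N-])c1ccc(OC)c(C/C=C(\C)CCC=C(C)C)c1O[Si](C)(C)C(C)(C)C | intermediate
18 | rhodium carbene formed from 17 (carbene carbon bound to one rhodium of Rh2(PTAD)4; the catalyst core is drawn as [Rh]) | COc1cc(O[Si](C(C)C)(C(C)C)C(C)C)cc(OC)c1C(=O)C(=[Rh])c1ccc(OC)c(C/C=C(\C)CCC=C(C)C)c1O[Si](C)(C)C(C)(C)C | intermediate
19 | (3S)-3-[2-(tert-butyldimethylsilyloxy)-3-geranyl-4-methoxyphenyl]-5-methoxy-7-(triisopropylsilyloxy)chroman-4-one | COc1ccc([C@H]2COc3cc(O[Si](C(C)C)(C(C)C)C(C)C)cc(OC)c3C2=O)c(O[Si](C)(C)C(C)(C)C)c1C/C=C(\C)CCC=C(C)C | intermediate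
20 | iodomagnesium 5-phenoxide of 21 | COc1ccc([C@H]2COc3cc(O[Si](C(C)C)(C(C)C)C(C)C)cc(O[Mg]I)c3C2=O)c(O[Si](C)(C)C(C)(C)C)c1C/C=C(\C)CCC=C(C)C | intermediate
21 | (3S)-3-[2-(tert-butyldimethylsilyloxy)-3-geranyl-4-methoxyphenyl]-5-hydroxy-7-(triisopropylsilyloxy)chroman-4-one | COc1ccc([C@H]2COc3cc(O[Si](C(C)C)(C(C)C)C(C)C)cc(O)c3C2=O)c(O[Si](C)(C)C(C)(C)C)c1C/C=C(\C)CCC=C(C)C | intermediate
22 | (3S)-3-(3-geranyl-2-hydroxy-4-methoxyphenyl)-5,7-dihydroxychroman-4-one | COc1ccc([C@H]2COc3cc(O)cc(O)c3C2=O)c(O)c1C/C=C(\C)CCC=C(C)C | target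

**Step count and risks**

Total steps: 12. Longest linear sequence: 10 steps (steps 1–5 and 8–12, from 3-methoxyphenol); the ring A branch (steps 6–7) joins at step 8.

Steps most likely to fail:

Step 10 (the step beyond known chemistry). The carbene may be drained by oxonium ylide formation at the methoxy oxygen followed by methyl shift, or by dimerisation, or the insertion may proceed with poor face selectivity. The fallback uses known chemistry, sets out from 16 and returns at 19. Deoxybenzoin 16 would be monodemethylated at the chelated methoxy group with MgI2·OEt2 to 2-[2-(tert-butyldimethylsilyloxy)-3-geranyl-4-methoxyphenyl]-1-[2-hydroxy-6-methoxy-4-(triisopropylsilyloxy)phenyl]ethanone F1. Heating with N,N-dimethylformamide dimethyl acetal in toluene would supply C2 and close ring C to the isoflavone 3-[2-(tert-butyldimethylsilyloxy)-3-geranyl-4-methoxyphenyl]-5-methoxy-7-(triisopropylsilyloxy)chromen-4-one F2. Noyori–Ikariya transfer hydrogenation with RuCl(p-cymene)(TsDPEN) (the enantiomer that leads to the 3S,4S product) and HCO2H/Et3N would reduce the C2=C3 bond and then the ketone, with dynamic kinetic resolution of the labile C3 centre, to the cis alcohol (3S,4S)-3-[2-(tert-butyldimethylsilyloxy)-3-geranyl-4-methoxyphenyl]-5-methoxy-7-(triisopropylsilyloxy)chroman-4-ol F3. Dess–Martin oxidation in CH2Cl2 at 0 °C would then return ketone 19 without base.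

Step 11. Lewis-acid-promoted enolisation may erode the C3 configuration, or the diene chain may be protonated and cyclise, while the methyl ether is cleaved. The fallback moves the demethylation ahead of the stereocentre and the geranyl group; it sets out from 15 and returns at 22.
- BCl3 (CH2Cl2, −78 °C) would cleave one chelated methyl ether of 15 to 1-[2-hydroxy-6-methoxy-4-(triisopropylsilyloxy)phenyl]ethanone F4.
- TBSOTf/2,6-lutidine would give 1-[2-(tert-butyldimethylsilyloxy)-6-methoxy-4-(triisopropylsilyloxy)phenyl]ethanone F5.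
- α-Arylation with 9 as in step 8 would give 2-[2-(tert-butyldimethylsilyloxy)-3-geranyl-4-methoxyphenyl]-1-[2-(tert-butyldimethylsilyloxy)-6-methoxy-4-(triisopropylsilyloxy)phenyl]ethanone F6.
- Diazo transfer as in step 9 would give the corresponding 2-diazo ketone F7.
- Rhodium-carbene insertion into the one remaining methoxy group would give (3S)-5-(tert-butyldimethylsilyloxy)-3-[2-(tert-butyldimethylsilyloxy)-3-geranyl-4-methoxyphenyl]-7-(triisopropylsilyloxy)chroman-4-one F8.
- Buffered HF·pyridine would remove all three silyl groups at once to give 22, so that no Lewis acid meets the stereocentre.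

Step 8. The base may strip or shift the silyl groups, coupling at the ortho-substituted bromide may be sluggish, or the ketone may be arylated twice. The fallback forms the C4–C4a bond instead of the C3–C1' bond; it sets out from 9 and returns at 16. Palladium-catalysed coupling of 9 with the Reformatsky reagent BrZnCH2CO2Et (Pd(dba)2/XPhos, THF, neutral conditions) would give ethyl 2-[2-(tert-butyldimethylsilyloxy)-3-geranyl-4-methoxyphenyl]acetate F9. Me(MeO)NH·HCl with i-PrMgCl (THF, −20 °C) would convert it into 2-[2-(tert-butyldimethylsilyloxy)-3-geranyl-4-methoxyphenyl]-N-methoxy-N-methylacetamide F10. Aryllithium 13, made from 11 as in step 7, would then be acylated by F10 at −78 °C to give deoxybenzoin 16.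

**Further compounds**

F1 | step 10 | 2-[2-(tert-butyldimethylsilyloxy)-3-geranyl-4-methoxyphenyl]-1-[2-hydroxy-6-methoxy-4-(triisopropylsilyloxy)phenyl]ethanone | COc1cc(O[Si](C(C)C)(C(C)C)C(C)C)cc(O)c1C(=O)Cc1ccc(OC)c(C/C=C(\C)CCC=C(C)C)c1O[Si](C)(C)C(C)(C)C
F2 | step 10 | 3-[2-(tert-butyldimethylsilyloxy)-3-geranyl-4-methoxyphenyl]-5-methoxy-7-(triisopropylsilyloxy)chromen-4-one | COc1ccc(-c2coc3cc(O[Si](C(C)C)(C(C)C)C(C)C)cc(OC)c3c2=O)c(O[Si](C)(C)C(C)(C)C)c1C/C=C(\C)CCC=C(C)C
F3 | step 10 | (3S,4S)-3-[2-(tert-butyldimethylsilyloxy)-3-geranyl-4-methoxyphenyl]-5-methoxy-7-(triisopropylsilyloxy)chroman-4-ol | COc1ccc([C@H]2COc3cc(O[Si](C(C)C)(C(C)C)C(C)C)cc(OC)c3[C@H]2O)c(O[Si](C)(C)C(C)(C)C)c1C/C=C(\C)CCC=C(C)C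
F4 | step 11 | 1-[2-hydroxy-6-methoxy-4-(triisopropylsilyloxy)phenyl]ethanone | CC(=O)c1c(O)cc(O[Si](C(C)C)(C(C)C)C(C)C)cc1OC
F5 | step 11 | 1-[2-(tert-butyldimethylsilyloxy)-6-methoxy-4-(triisopropylsilyloxy)phenyl]ethanone | CC(=O)c1c(O[Si](C)(C)C(C)(C)C)cc(O[Si](C(C)C)(C(C)C)C(C)C)cc1OC
F6 | step 11 | 2-[2-(tert-butyldimethylsilyloxy)-3-geranyl-4-methoxyphenyl]-1-[2-(tert-butyldimethylsilyloxy)-6-methoxy-4-(triisopropylsilyloxy)phenyl]ethanone | COc1cc(O[Si](C(C)C)(C(C)C)C(C)C)cc(O[Si](C)(C)C(C)(C)C)c1C(=O)Cc1ccc(OC)c(C/C=C(\C)CCC=C(C)C)c1O[Si](C)(C)C(C)(C)C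
F7 | step 11 | 2-diazo-2-[2-(tert-butyldimethylsilyloxy)-3-geranyl-4-methoxyphenyl]-1-[2-(tert-butyldimethylsilyloxy)-6-methoxy-4-(triisopropylsilyloxy)phenyl]ethanone | COc1cc(O[Si](C(C)C)(C(C)C)C(C)C)cc(O[Si](C)(C)C(C)(C)C)c1C(=O)C(=[N+]=[N-])c1ccc(OC)c(C/C=C(\C)CCC=C(C)C)c1O[Si](C)(C)C(C)(C)C
F8 | step 11 | (3S)-5-(tert-butyldimethylsilyloxy)-3-[2-(tert-butyldimethylsilyloxy)-3-geranyl-4-methoxyphenyl]-7-(triisopropylsilyloxy)chroman-4-one | COc1ccc([C@H]2COc3cc(O[Si](C(C)C)(C(C)C)C(C)C)cc(O[Si](C)(C)C(C)(C)C)c3C2=O)c(O[Si](C)(C)C(C)(C)C)c1C/C=C(\C)CCC=C(C)C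
F9 | step 8 | ethyl 2-[2-(tert-butyldimethylsilyloxy)-3-geranyl-4-methoxyphenyl]acetate | CCOC(=O)Cc1ccc(OC)c(C/C=C(\C)CCC=C(C)C)c1O[Si](C)(C)C(C)(C)C
F10 | step 8 | 2-[2-(tert-butyldimethylsilyloxy)-3-geranyl-4-methoxyphenyl]-N-methoxy-N-methylacetamide | CON(C)C(=O)Cc1ccc(OC)c(C/C=C(\C)CCC=C(C)C)c1O[Si](C)(C)C(C)(C)C
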